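The carbocycle of the target (C1 carries the side chain, C2 is the methylene, C3 and C4 carry the epoxide with the methyl on C4, C5 is the ketone, C6 bears the acetate) is read as a masked 2-methylcyclohex-2-enone whose C5 carbonyl lies 1,3 to the C1 stereocentre. Cutting C1–C6 and C3=C4 leaves a silyl-capped pent-2-en-4-ynal (C3, C2, C1 and the alkyne that becomes the C7 alkenyl unit) and tert-butyl 3-oxopentanoate (C6, C5, C4, methyl). One amine-catalysed Michael/aldol condensation should close this ring and fix C1; the other ring stereocentres are then relayed from C1, and the side-chain carbinol centre is set by a chiral chromium catalyst.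

Key step: step 3

Numbering used in the text: ring atoms C1–C6 as above; C7 is the alkene carbon on C1 and C8 the carbinol carbon next to it. Compound names use their own locants.

Assumption: in step 9 the facial sense induced by the chiral sulfonamide–oxazoline ligand is not predicted here; the antipode (both are made from D- or L-valinol) that leads to the 8S alcohol is the one meant.

Step 1
Reactants: 1 ethynyltriisopropylsilane
Product: 3 3-(triisopropylsilyl)prop-2-ynal, via lithium acetylide 2 (not isolated)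
Conditions: n-BuLi, THF, −78 °C; DMF, −78 °C → rt; inverse quench into cold aq. KH2PO4
Reagents that add atoms: N,N-dimethylformamide, CN(C)C=O
Why: Deprotonation of the terminal alkyne and formylation of the lithium acetylide with DMF should give the ynal, the buffered inverse quench keeping the released dimethylamine from adding to it.

Step 2
Reactants: 3 3-(triisopropylsilyl)prop-2-ynal, 4 (triphenylphosphoranylidene)acetaldehyde
Product: 5 (2E)-5-(triisopropylsilyl)pent-2-en-4-ynal
Conditions: toluene, rt
Reagents that add atoms: none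
Why: Wittig olefination with the stabilised formylmethylene ylide should give the E-enal, a second homologation being slow because the ynal is much more electrophilic than the conjugated product.

Step 3
Reactants: 5 (2E)-5-(triisopropylsilyl)pent-2-en-4-ynal, 6 tert-butyl 3-oxopentanoate
Product: 8 tert-butyl (1S,6R)-3-methyl-2-oxo-6-[(triisopropylsilyl)ethynyl]cyclohex-3-ene-1-carboxylate, via Michael adduct 7 (not isolated)
Conditions: (S)-2-{bis[3,5-bis(trifluoromethyl)phenyl][(trimethylsilyl)oxy]methyl}pyrrolidine (10 mol %), PhCO2H (10 mol %), toluene, 0 °C → rt; then TsOH·H2O (20 mol %), 40 °C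
Reagents that add atoms: none
Why: The amine and 5 form an s-trans iminium ion, the enol of 6 adds 1,4 at C1, hydrolysis frees aldehyde 7, and under acid the enol of the ethyl ketone (C4) attacks the aldehyde carbon C3 and water is lost to give the C3=C4 enone. The closest known reaction type is the diarylprolinol-silyl-ether-catalysed Michael addition of β-keto esters to enals followed by acid-promoted intramolecular aldol condensation to cyclohex-2-enones. The six-membered ring closes in a 6-(enolexo)-exo-trig aldol mode, the only other enol (at C6) leading to a cyclobutane. C1 is controlled by the catalyst, whose diarylsilyloxymethyl arm blocks the Re face of C1 so that C6 bonds on the Si face (R at this carbon, which is the spatial arrangement drawn for C1 in the target), while C6 lies between two carbonyl groups and settles by enolisation trans to the alkynyl group. The step needs 1,4- over 1,6-addition, which the bulky triisopropylsilyl cap at the alkyne terminus secures, and it needs the ester to outlast ring closure, for which the mild acid stage at 40 °C is chosen.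

Step 4
Reactants: 8 tert-butyl (1S,6R)-3-methyl-2-oxo-6-[(triisopropylsilyl)ethynyl]cyclohex-3-ene-1-carboxylate
Product: 10 (5R)-2-methyl-5-[(triisopropylsilyl)ethynyl]cyclohex-2-en-1-one, via β-keto acid 9 (not isolated)
Conditions: TsOH·H2O (0.5 equiv), toluene, 80 °C
Reagents that add atoms: none
Why: Acid-catalysed loss of isobutene from the tert-butyl ester and decarboxylation of the β-keto acid should give the enone, the non-enolisable C1 keeping its configuration.

Step 5
Reactants: 10 (5R)-2-methyl-5-[(triisopropylsilyl)ethynyl]cyclohex-2-en-1-one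
Product: 11 (5R)-5-ethynyl-2-methylcyclohex-2-en-1-one
Conditions: Bu4NF (1.1 equiv), THF, 0 °C
Reagents that add atoms: none
Why: Fluoride-induced protodesilylation of the alkynylsilane is done here, while the only other function is a robust enone.

Step 6
Reactants: 11 (5R)-5-ethynyl-2-methylcyclohex-2-en-1-one
Product: 12 (5R)-5-(1-iodoethenyl)-2-methylcyclohex-2-en-1-one
Conditions: NaI, Me3SiCl, H2O (0.5 equiv), MeCN, 0 °C → rt; aq. NaHCO3/Na2S2O3 work-up
Reagents that add atoms: sodium iodide, [Na+].[I-]
Why: Markovnikov hydroiodination of the terminal alkyne by HI made in the flask should give the 2-iodoalkene, any reversible iodide adduct of the enone reverting on the basic work-up.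

Step 7
Reactants: 12 (5R)-5-(1-iodoethenyl)-2-methylcyclohex-2-en-1-one
Product: 13 (1S,6R)-6-(1-iodoethenyl)-3-methyl-2-oxocyclohex-3-en-1-yl acetate
Conditions: Mn(OAc)3·2H2O (3 equiv), benzene/AcOH (10:1), reflux
Reagents that add atoms: manganese triacetate dihydrate, CC(=O)[O-].CC(=O)[O-].CC(=O)[O-].[Mn+3].O.O
Why: α′-Acetoxylation of the enone through the trivalent manganese enolate at C6 should deliver acetate anti to the neighbouring 1-iodovinyl group (a close analogue of the isopropenyl group of carvone), the trans-diequatorial product also being the thermodynamic epimer.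

Step 8
Reactants: 14 4-methylpent-3-en-1-ol
Product: 15 4-methylpent-3-enal
Conditions: DMP, NaHCO3, CH2Cl2, 0 °C → rt; solution used at once
Reagents that add atoms: none
Why: Buffered Dess–Martin oxidation is non-basic, so the β,γ-alkene should not move into conjugation before the volatile aldehyde is used.

Step 9
Reactants: 13 (1S,6R)-6-(1-iodoethenyl)-3-methyl-2-oxocyclohex-3-en-1-yl acetate, 15 4-methylpent-3-enal
Product: 16 (1S,6S)-6-[(3S)-3-hydroxy-6-methylhepta-1,5-dien-2-yl]-3-methyl-2-oxocyclohex-3-en-1-yl acetate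
Conditions: CrCl2 (10 mol %), N-[2-(4-isopropyl-4,5-dihydrooxazol-2-yl)-6-methylphenyl]methanesulfonamide (11 mol %), 1,8-bis(dimethylamino)naphthalene (11 mol %), NiCl2·(2,9-dimethyl-1,10-phenanthroline) (2 mol %), Mn powder, Cp2ZrCl2, LiCl, MeCN, rt
Reagents that add atoms: none
Why: In this catalytic asymmetric Nozaki–Hiyama–Kishi coupling zerovalent nickel inserts into the C–I bond, the alkenyl group passes to ligand-bound chromium and adds only to the aldehyde, so that C8 is set by the chiral ligand (reagent control) while ketone, enone and acetate should stay untouched at the low concentration of divalent chromium.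

Step 10
Reactants: 16 (1S,6S)-6-[(3S)-3-hydroxy-6-methylhepta-1,5-dien-2-yl]-3-methyl-2-oxocyclohex-3-en-1-yl acetate, 17 angelic acid [(2Z)-2-methylbut-2-enoic acid]
Product: 19 (3S)-2-[(1S,2S)-2-acetoxy-4-methyl-3-oxocyclohex-4-en-1-yl]-6-methylhepta-1,5-dien-3-yl (2Z)-2-methylbut-2-enoate, via mixed anhydride 18 (not isolated)
Conditions: 17, 2,4,6-Cl3C6H2COCl, Et3N, toluene, rt; then 16, 80 °C
Reagents that add atoms: none
Why: Yamaguchi-type esterification through the 2,4,6-trichlorobenzoic mixed anhydride without DMAP is the established way to make angelates without Z-to-E isomerisation to the tiglate.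

Step 11
Reactants: 19 (3S)-2-[(1S,2S)-2-acetoxy-4-methyl-3-oxocyclohex-4-en-1-yl]-6-methylhepta-1,5-dien-3-yl (2Z)-2-methylbut-2-enoate
Product: 20 (3S)-2-[(1S,2S,3S)-2-acetoxy-3-hydroxy-4-methylcyclohex-4-en-1-yl]-6-methylhepta-1,5-dien-3-yl (2Z)-2-methylbut-2-enoate
Conditions: NaBH4, CeCl3·7H2O, MeOH, −78 °C; cold AcOH quench
Reagents that add atoms: none
Why: Luche 1,2-reduction with axial hydride attack on C5 of the half-chair (C1 and C6 substituents equatorial) should give the equatorial alcohol cis to the C1 side chain and trans to the acetate, as in the reduction of carvone to cis-carveol, and the cold quench guards against acetyl migration.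

Step 12
Reactants: 20 (3S)-2-[(1S,2S,3S)-2-acetoxy-3-hydroxy-4-methylcyclohex-4-en-1-yl]-6-methylhepta-1,5-dien-3-yl (2Z)-2-methylbut-2-enoate
Product: 21 (3S)-2-[(1R,2R,3S,4S,6S)-3-acetoxy-2-hydroxy-1-methyl-7-oxabicyclo[4.1.0]heptan-4-yl]-6-methylhepta-1,5-dien-3-yl (2Z)-2-methylbut-2-enoate
Conditions: VO(acac)2 (5 mol %), t-BuOOH (decane solution), CH2Cl2, 0 °C → rt
Reagents that add atoms: tert-butyl hydroperoxide, CC(C)(C)OO
Why: Hydroxyl-directed epoxidation should deliver oxygen to C3=C4 on the face of the C5 hydroxyl, that is cis to the C1 side chain, and leave the prenyl, 1,1-disubstituted and angelate alkenes alone, as the isopropenyl group of carveol is left.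

Step 13
Reactants: 21 (3S)-2-[(1R,2R,3S,4S,6S)-3-acetoxy-2-hydroxy-1-methyl-7-oxabicyclo[4.1.0]heptan-4-yl]-6-methylhepta-1,5-dien-3-yl (2Z)-2-methylbut-2-enoate
Product: 22 (3S)-2-[(1S,3S,4S,6S)-3-acetoxy-1-methyl-2-oxo-7-oxabicyclo[4.1.0]heptan-4-yl]-6-methylhepta-1,5-dien-3-yl (2Z)-2-methylbut-2-enoate
Conditions: DMP, NaHCO3, CH2Cl2, 0 °C → rt
Reagents that add atoms: none
Why: Buffered Dess–Martin oxidation of the secondary epoxy alcohol should give the α,β-epoxy ketone without epimerising C6 or opening the epoxide.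

Compound list
1 | ethynyltriisopropylsilane | C#C[Si](C(C)C)(C(C)C)C(C)C | starting material
2 | lithium (triisopropylsilyl)acetylide | [Li]C#C[Si](C(C)C)(C(C)C)C(C)C | intermediate (not isolated)
3 | 3-(triisopropylsilyl)prop-2-ynal | O=CC#C[Si](C(C)C)(C(C)C)C(C)C | intermediate
4 | (triphenylphosphoranylidene)acetaldehyde | O=CC=P(c1ccccc1)(c1ccccc1)c1ccccc1 | starting material
5 | (2E)-5-(triisopropylsilyl)pent-2-en-4-ynal | O=C/C=C/C#C[Si](C(C)C)(C(C)C)C(C)C | intermediate
6 | tert-butyl 3-oxopentanoate | CCC(=O)CC(=O)OC(C)(C)C | starting material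
7 | tert-butyl (3R)-3-(2-oxoethyl)-2-propanoyl-5-(triisopropylsilyl)pent-4-ynoate (C2 epimers) | CCC(=O)C(C(=O)OC(C)(C)C)[C@@H](CC=O)C#C[Si](C(C)C)(C(C)C)C(C)C | intermediate (not isolated)
8 | tert-butyl (1S,6R)-3-methyl-2-oxo-6-[(triisopropylsilyl)ethynyl]cyclohex-3-ene-1-carboxylate (trans) | CC(C)[Si](C(C)C)(C(C)C)C#C[C@@H]1CC=C(C)C(=O)[C@H]1C(=O)OC(C)(C)C | intermediate
9 | (1S,6R)-3-methyl-2-oxo-6-[(triisopropylsilyl)ethynyl]cyclohex-3-ene-1-carboxylic acid | CC(C)[Si](C(C)C)(C(C)C)C#C[C@@H]1CC=C(C)C(=O)[C@H]1C(=O)O | intermediate (not isolated)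
10 | (5R)-2-methyl-5-[(triisopropylsilyl)ethynyl]cyclohex-2-en-1-one | CC(C)[Si](C(C)C)(C(C)C)C#C[C@@H]1CC=C(C)C(=O)C1 | intermediate
11 | (5R)-5-ethynyl-2-methylcyclohex-2-en-1-one | C#C[C@@H]1CC=C(C)C(=O)C1 | intermediate
12 | (5R)-5-(1-iodoethenyl)-2-methylcyclohex-2-en-1-one | C=C(I)[C@@H]1CC=C(C)C(=O)C1 | intermediate
13 | (1S,6R)-6-(1-iodoethenyl)-3-methyl-2-oxocyclohex-3-en-1-yl acetate (acetate trans to iodovinyl) | C=C(I)[C@@H]1CC=C(C)C(=O)[C@H]1OC(C)=O | intermediate
14 | 4-methylpent-3-en-1-ol | CC(C)=CCCO | starting material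
15 | 4-methylpent-3-enal | CC(C)=CCC=O | intermediate
16 | (1S,6S)-6-[(3S)-3-hydroxy-6-methylhepta-1,5-dien-2-yl]-3-methyl-2-oxocyclohex-3-en-1-yl acetate | C=C([C@H](CC=C(C)C)O)[C@@H]1CC=C(C)C(=O)[C@H]1OC(C)=O | intermediate
17 | angelic acid, (2Z)-2-methylbut-2-enoic acid | C/C=C(/C)C(=O)O | starting material
18 | (2Z)-2-methylbut-2-enoic 2,4,6-trichlorobenzoic anhydride | C/C=C(/C)C(=O)OC(=O)c1c(Cl)cc(Cl)cc1Cl | intermediate (not isolated)
19 | (3S)-2-[(1S,2S)-2-acetoxy-4-methyl-3-oxocyclohex-4-en-1-yl]-6-methylhepta-1,5-dien-3-yl (2Z)-2-methylbut-2-enoate | C=C([C@H](CC=C(C)C)OC(=O)/C(C)=C\C)[C@@H]1CC=C(C)C(=O)[C@H]1OC(C)=O | intermediate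
20 | (3S)-2-[(1S,2S,3S)-2-acetoxy-3-hydroxy-4-methylcyclohex-4-en-1-yl]-6-methylhepta-1,5-dien-3-yl (2Z)-2-methylbut-2-enoate (hydroxyl cis to the side chain, trans to the acetate) | C=C([C@H](CC=C(C)C)OC(=O)/C(C)=C\C)[C@@H]1CC=C(C)[C@H](O)[C@H]1OC(C)=O | intermediate
21 | (3S)-2-[(1R,2R,3S,4S,6S)-3-acetoxy-2-hydroxy-1-methyl-7-oxabicyclo[4.1.0]heptan-4-yl]-6-methylhepta-1,5-dien-3-yl (2Z)-2-methylbut-2-enoate (epoxide cis to hydroxyl and side chain) | C=C([C@H](CC=C(C)C)OC(=O)/C(C)=C\C)[C@@H]1C[C@@H]2O[C@]2(C)[C@H](O)[C@H]1OC(C)=O | intermediate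
22 | (3S)-2-[(1S,3S,4S,6S)-3-acetoxy-1-methyl-2-oxo-7-oxabicyclo[4.1.0]heptan-4-yl]-6-methylhepta-1,5-dien-3-yl (2Z)-2-methylbut-2-enoate | C=C([C@H](CC=C(C)C)OC(=O)/C(C)=C\C)[C@@H]1C[C@@H]2O[C@]2(C)C(=O)[C@H]1OC(C)=O | target

Total step count: 13. Longest linear sequence: 12 (steps 1–7 and 9–13; step 8 makes the aldehyde partner).

Steps most likely to fail

Step 9. The ligand may be mismatched with the existing C1 centre, so that facial selectivity at C8 is poor. The fallback sets out from 13 and 15: a ligand-free coupling (CrCl2, NiCl2 cat., DMSO/THF, rt) is run without stereocontrol and the two C8 epimers are separated by chromatography. The 8S epimer is 16 and goes on through step 10. The 8R epimer, (1S,6S)-6-[(3R)-3-hydroxy-6-methylhepta-1,5-dien-2-yl]-3-methyl-2-oxocyclohex-3-en-1-yl acetate F1, is esterified with angelic acid 17 under Mitsunobu conditions (PPh3, DIAD, toluene, 0 °C), which inverts C8 and comes back to the route at 19.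

Step 3. Enolisation of the ethyl ketone toward C4 may be slow, so that the hemiacetal form of 7 dehydrates to a 4H-pyran or the ester is lost before the ring closes. The fallback sets out from 5 and uses tert-butyl 3-oxobutanoate in place of 6 with the same amine catalyst, then TsOH·H2O in toluene at 80 °C. The more easily enolised methyl ketone closes the ring, and tert-butyl (1S,6R)-2-oxo-6-[(triisopropylsilyl)ethynyl]cyclohex-3-ene-1-carboxylate F2 (not isolated) loses isobutene and CO2 in the same pot to give (5R)-5-[(triisopropylsilyl)ethynyl]cyclohex-2-en-1-one F3. α-Iodination (I2, pyridine, CH2Cl2, rt) gives (5R)-2-iodo-5-[(triisopropylsilyl)ethynyl]cyclohex-2-en-1-one F4. Suzuki–Miyaura methylation (MeB(OH)2, Pd(OAc)2, SPhos, K3PO4, toluene/H2O, 80 °C) then installs the C4 methyl and comes back at 10.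

Step 7. Conversion may be low, the acetate may enter on both faces of C6, or radical side reactions may occur in hot benzene. The fallback sets out from 12: kinetic α′-deprotonation and silylation (LiN(SiMe3)2, Me3SiCl, THF, −78 °C) gives the silyl dienol ether {[(3R)-3-(1-iodoethenyl)-6-methylcyclohexa-1,5-dien-1-yl]oxy}trimethylsilane F5. Rubottom oxidation (mCPBA, NaHCO3, CH2Cl2, −20 °C, then dilute acid) should attack anti to the iodovinyl group and give (5R,6S)-6-hydroxy-5-(1-iodoethenyl)-2-methylcyclohex-2-en-1-one F6. Acetylation (Ac2O, pyridine, DMAP cat., 0 °C) comes back at 13.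

Further compounds
F1 | step 9 | (1S,6S)-6-[(3R)-3-hydroxy-6-methylhepta-1,5-dien-2-yl]-3-methyl-2-oxocyclohex-3-en-1-yl acetate | C=C([C@@H](CC=C(C)C)O)[C@@H]1CC=C(C)C(=O)[C@H]1OC(C)=O
F2 | step 3 | tert-butyl (1S,6R)-2-oxo-6-[(triisopropylsilyl)ethynyl]cyclohex-3-ene-1-carboxylate | CC(C)[Si](C(C)C)(C(C)C)C#C[C@@H]1CC=CC(=O)[C@H]1C(=O)OC(C)(C)C
F3 | step 3 | (5R)-5-[(triisopropylsilyl)ethynyl]cyclohex-2-en-1-one | CC(C)[Si](C(C)C)(C(C)C)C#C[C@@H]1CC=CC(=O)C1
F4 | step 3 | (5R)-2-iodo-5-[(triisopropylsilyl)ethynyl]cyclohex-2-en-1-one | CC(C)[Si](C(C)C)(C(C)C)C#C[C@@H]1CC=C(I)C(=O)C1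
F5 | step 7 | {[(3R)-3-(1-iodoethenyl)-6-methylcyclohexa-1,5-dien-1-yl]oxy}trimethylsilane | C=C(I)[C@@H]1CC=C(C)C(O[Si](C)(C)C)=C1
F6 | step 7 | (5R,6S)-6-hydroxy-5-(1-iodoethenyl)-2-methylcyclohex-2-en-1-one | C=C(I)[C@@H]1CC=C(C)C(=O)[C@H]1O
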